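## The problem

The target 26 is a linear prodelphinidin trimer in which three 2,3-cis flavan-3-ol units of the epigallocatechin type are joined head to tail by two aryl–alkyl bonds, top C4 to middle C8 and middle C4 to bottom C8, and O3 of the middle unit carries a galloyl ester. There are eight stereocentres: C2, C3 and C4 of the top and middle units, and C2 and C3 of the bottom unit. Within a unit, C2 and C3 steer C4, because a nucleophile adds to a flavan-4-yl cation anti to the C2 aryl group and the C3 oxygen; this gives the 3,4-trans (4β) linkage that is needed twice. Nothing steers the bottom unit, whose C2 lies four bonds from the nearest stereocentre (middle C4), so its C2/C3 pair needs reagent control. The 18 phenols (three pyrogallol rings and a gallate among them) are sensitive to air and base, the benzylic interflavan bonds are cleaved by strong acid, C2 epimerises in base once phenols are free, and the gallate does not survive hydroxide or alkoxide. All phenols therefore stay masked as benzyl ethers until a neutral final step. The feature that makes the key step possible is that C4 of the bottom unit is an unsubstituted methylene: the bottom pyran (O1, C2, C3, C4, C4a, C8a) can be closed at the C3-ketone level from the phenol oxygen on C8a and a carbenoid C2 placed between ring B and the C3 carbonyl, and in the resulting flavan-3-one C2 is stereolabile, so one later reduction can set C2 and C3 together.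

## Retrosynthesis

**26 ⇒ 25 ⇒ 24.** The last bonds made are nineteen O–H bonds (hydrogenolysis of all benzyl ethers of 25) and, before that, the C3–H bond of the bottom unit. Reducing ketone 24 under conditions that equilibrate C2 sets both bottom stereocentres in one step. Benzyl is the only protecting group in the late intermediates, so a single neutral operation unmasks everything.

**24 ⇒ 23 (key disconnection).** The O1–C2 bond of the bottom pyran is cut to give the α-aryl-α-diazo ketone 23 with a free phenol on the neighbouring ring. Cutting C4–C4a instead would need a Friedel–Crafts closure onto a ring already carrying the bulky dimer, and cutting C2–C3 would leave two centres to be built acyclically. The O1–C2 cut uses the phenol that the preceding C-arylation provides, removes one ring and one (uncontrolled, stereolabile) centre, and asks of the forward step only chemoselective O–H insertion.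

**23 ⇒ 22 ⇒ 21 ⇒ 19 ⇒ 18 ⇒ 17 ⇒ 10 + 16.** The diazo group is traced back to a diazo transfer onto the unsymmetrical 1,3-diarylpropan-2-one 21; only the methylene next to the unhindered gallyl ring should enolise readily. This is shorter than acylating an electron-rich aryldiazomethane with an arylacetyl chloride, and it avoids that unstable diazoalkane. The ketone is the cleavage product of the 1,1-disubstituted alkene 19. Its carbon chain is placed by a Claisen rearrangement of ether 17, which delivers the 2-(arylmethyl)allyl group to the only hydrogen-bearing ortho carbon and forms the future C4–C4a bond regiospecifically. The phenol of 18 is silylated (19) until just before the key step, so that neither periodate, nor hemiketal/benzofuran formation, nor attack of a phenoxide on the sulfonyl azide can interfere. Ether 17 comes from phenol 10 and allylic alcohol 16.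

**10 ⇒ 8 + 9.** The bond from middle C4 to the phloroglucinol ring is cut. The forward reaction is capture of the middle flavan-4-yl cation, generated from thioether 8 by thiophilic AgBF4, by 3,5-bis(benzyloxy)phenol 9. It must go through a carbon ortho to the hydroxyl and from the β-face; both are favoured by sterics, and the face also by the participating gallate.

**8 ⇒ 4 + 7.** The top C4–middle C8 bond is cut. Donor 4 carries an oxygen leaving group at C4 and acceptor 7 a C4 arylthio group, so an oxophilic Lewis acid activates only 4. The middle unit thus arrives with its next leaving group already in place, and no oxidation of a dimer at one of two benzylic positions is needed.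

**4 and 7 ⇒ 3 ⇒ 2 ⇒ 1.** Both upper units come from one benzylated, C4-oxidised intermediate 3, made from natural epigallocatechin 1 via 2. Benzylation of O3 gives 4; exchange of the C4 ether for a thioether (5) and esterification with acid 6 give 7. Four of the eight stereocentres (C2 and C3 of the top and middle units) are taken from 1, and they control the two C4 centres.

**16 ⇒ 12 + 13; 12 ⇒ 11.** The allylic alcohol is cut between its internal alkene carbon and the benzylic carbon: carbomagnesiation of propargyl alcohol 13 with the Grignard reagent 14 derived from chloride 12, itself made from commercial alcohol 11.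

## Roads not taken

**Alternative 1: benzannulation builds the middle ring A.** The cut removes three bonds of the middle ring A (C8–C8a, C8a–C4a, C6–C7). In the forward sense, heating 3-benzyloxycyclobutenone A3 with the top-unit siloxyalkyne A2 would give phenol A1 by a Danheiser benzannulation (four-electron ring opening, [2+2] addition, second ring opening, six-electron electrocyclisation).
- Merits: the interflavan connectivity is fixed by construction, so there is no 4→6 isomer, no oligomerisation and no excess of a valuable partner. The three oxygens of the new ring arrive differentiated.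
- Weak points: A1 holds only one of the six rings still missing. The middle pyran with three contiguous centres (C4 bearing the bottom unit) and its gallate would have to be built without chiral-pool help, a harder version of the problem the chosen plan solves once for an unsubstituted C4. A2 also needs a sensitive ynol ether on a benzylic carbon.
- Comparison: this road is better in regiocontrol of the top–middle bond. The chosen plan sets against it that both upper units come intact from natural material, which supplies four stereocentres and controls two more, and that only one pyran ring is made.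

**Alternative 2: reverse-polarity Friedel–Crafts closure of the top pyran.** The cut is top C4–C4a. Acid would ionise the C4 carbinol of the open-chain precursor A5, and the 3,5-bis(benzyloxy)phenyl ether on C2 would attack through an ortho carbon to give the silyl-protected trimer A4.
- Merits: the closure is intramolecular, both ortho carbons are equivalent, the top–middle aryl bond exists before cyclisation (no regiochemical ambiguity, no excess nucleophile), and the silyl ether at middle O3 allows late galloylation.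
- Weak points: top C4 is set in the cyclisation of a planar cation flanked by a very large substituent, which is less predictable than anti attack on a preformed flavan ring. A5 contains an acid-labile benzylic aryl ether at C2 that can ionise in competition. Top C2 and C3 must be made by acyclic stereocontrol, and the middle and bottom units must already be joined and functionalised at middle C8 before A5 can be assembled, so the route is long.
- Comparison: A4 is as advanced as the chosen key-step product, and this road avoids the excess of acceptor used in step 6. The chosen plan sets against it the established facial selectivity of cation capture on intact rings and a three-step supply of the top unit.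

**Alternative 3: three-component o-quinone methide cycloaddition.** The cut removes C4–C4a, C3–C4 and O1–C2 of the middle pyran. An arylboronic-acid-templated condensation of phenol A7 with aldehyde A8 would release the o-quinone methide A10, which adds the Z-alkenylboronate A9 in a [4+2] mode to give A6; oxidation of the C–B bond with retention and galloylation would follow.
- Merits: this is the most convergent road, with three bonds, one ring and three stereocentres formed in one operation, 2,3-cis from the alkene geometry, O3 differentiated as boron, and both outer units from natural material.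
- Weak points: A10 is planar and its faces differ only through remote chirality, so the absolute sense at the three new centres and the C3/C4 relationship are not reliably controlled. A9, a Z-styrenylboronate, is a sluggish partner that can isomerise at the temperatures needed, and the methide carbon of A10 is hindered by the flavan-8-yl group.
- Comparison: if facial control held, this road would be shorter than the chosen plan and would build more complexity in its key step. The chosen plan sets against it that every centre comes from the chiral pool, from anti attack on a flavan cation, or from one reagent-controlled reduction whose wrong isomer can be oxidised back and recycled.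

Key step: step 16

Conventions: flavan numbering is used for each unit (top, middle, bottom). 4β means a C4 substituent trans to O3 and to the C2 aryl group. All flavan units are (2R,3R) unless stated; 5, 7 and the middle unit of 8 are (2R,3S), and the middle unit of A6 is (2S,3R).

Remark 1: the TsDPEN catalyst is used as the enantiomer matched to the 2R epimer of 24 (Si-face hydride delivery at C3).

Remark 2: the 4β configuration drawn for the ether and thioether groups of 3, 4, 5, 7 and 8 is the expected one and is erased on ionisation. Compound 24 forms as interconverting C2 epimers (2R drawn), and diol 20 as a mixture at its transient carbinol carbon.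

Step 1
Reactants: 1 (−)-epigallocatechin
Product: 2 5,7,3',4',5'-penta-O-benzyl-(−)-epigallocatechin
Conditions: BnBr (5.5 equiv), K2CO3, DMF, −10 °C to rt, argon
Reagents that add atoms: benzyl bromide, BrCc1ccccc1
Why: Williamson etherification; carbonate deprotonates only the five phenols (the C3 alcohol stays free), and low temperature under argon limits C-benzylation, pyrogallol oxidation and base-induced C2 epimerisation; no stereocentre is touched.

Step 2
Reactants: 2 5,7,3',4',5'-penta-O-benzyl-(−)-epigallocatechin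
Product: 3 4β-(2-ethoxyethoxy)-5,7,3',4',5'-penta-O-benzylepigallocatechin
Conditions: DDQ (2 equiv), 2-ethoxyethanol (5 equiv), CH2Cl2, rt
Reagents that add atoms: 2-ethoxyethanol, CCOCCO
Why: DDQ oxidation of the electron-rich benzylic C4–H gives the flavan-4-yl cation stabilised by ring A, which the alcohol captures anti to the C2 aryl and C3 hydroxyl groups (4β expected); this configuration is erased when the group ionises later.

Step 3
Reactants: 3 4β-(2-ethoxyethoxy)-5,7,3',4',5'-penta-O-benzylepigallocatechin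
Product: 4 3,5,7,3',4',5'-hexa-O-benzyl-4β-(2-ethoxyethoxy)epigallocatechin (top donor)
Conditions: NaH, BnBr, Bu4NI (cat.), DMF, 0 °C to rt
Reagents that add atoms: benzyl bromide, BrCc1ccccc1
Why: Williamson benzylation of the only free hydroxyl through its sodium alkoxide; with every phenol capped there is no quinone-methide path to C2 epimerisation.

Step 4
Reactants: 3 4β-(2-ethoxyethoxy)-5,7,3',4',5'-penta-O-benzylepigallocatechin
Product: 5 4β-(2,6-dimethylphenylthio)-5,7,3',4',5'-penta-O-benzylepigallocatechin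
Conditions: 2,6-Me2C6H3SH (3 equiv), BF3·OEt2, CH2Cl2, −78 to −30 °C
Reagents that add atoms: 2,6-dimethylbenzenethiol, Cc1cccc(C)c1S
Why: Lewis-acid ionisation of the C4 ether and capture by the soft thiol (thiolysis-type SN1 exchange) anti to the C2 aryl and C3 hydroxyl groups, hence 4β; the thioether is the thermodynamic sink, and the two ortho methyl groups make its sulfur a poor nucleophile in step 6.

Step 5
Reactants: 5 4β-(2,6-dimethylphenylthio)-5,7,3',4',5'-penta-O-benzylepigallocatechin; 6 3,4,5-tris(benzyloxy)benzoic acid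
Product: 7 4β-(2,6-dimethylphenylthio)-5,7,3',4',5'-penta-O-benzylepigallocatechin 3-O-[3,4,5-tris(benzyloxy)benzoate] (middle acceptor)
Conditions: DCC, DMAP, CH2Cl2, rt
Reagents that add atoms: none
Why: Steglich esterification of the secondary C3 alcohol; the gallate goes in early and, as an electron-withdrawing ester next to C4, makes the C4–S bond less prone to ionise under the hard Lewis acid of step 6.

Step 6
Reactants: 4 3,5,7,3',4',5'-hexa-O-benzyl-4β-(2-ethoxyethoxy)epigallocatechin; 7 middle acceptor (3 equiv)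
Product: 8 top–middle dimer thioether [hexa-O-benzyl-epigallocatechin-(4β→8)-4β-(2,6-dimethylphenylthio)-penta-O-benzylepigallocatechin 3-O-tris(benzyloxy)benzoate]
Conditions: TMSOTf (0.2 equiv), 4 Å MS, CH2Cl2, −78 °C; Et3N quench
Reagents that add atoms: none
Why: Friedel–Crafts-type interflavan coupling in which the oxophilic silyl triflate ionises only the C4 alkoxy group of 4 while the thioether of 7 stays inert (hard/soft orthogonality, as with thioglycoside acceptors); C8 of 7, less hindered than C6, attacks the cation anti to the C2 aryl and C3 benzyloxy groups and sets top C4 as 4β; the excess of 7, recovered by chromatography, suppresses further chain growth.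

Step 7
Reactants: 8 top–middle dimer thioether; 9 3,5-bis(benzyloxy)phenol (5 equiv)
Product: 10 dimer phenol [as 8 but with a 2-hydroxy-4,6-bis(benzyloxy)phenyl group at middle C4β]
Conditions: AgBF4 (2 equiv), 4 Å MS, THF, 0 °C
Reagents that add atoms: none
Why: the thiophilic Ag+ ion of AgBF4 ionises the C4–S bond; the cation, shielded on the α-face by the C2 aryl group and the participating 3-O-acyl group, is attacked on the β-face by the phenol through a carbon ortho to OH (two equivalent positions, each less hindered than the para carbon between two benzyloxy groups), which sets middle C4 as 4β; the excess of 9 outcompetes the A rings of the dimer.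

Step 8
Reactants: 11 [3,4,5-tris(benzyloxy)phenyl]methanol
Product: 12 5-(chloromethyl)-1,2,3-tris(benzyloxy)benzene
Conditions: SOCl2, DMF (cat.), CH2Cl2, 0 °C to rt
Reagents that add atoms: thionyl chloride, ClS(Cl)=O
Why: chlorodehydroxylation of a benzylic alcohol through its chlorosulfite; the aryl benzyl ethers are inert.

Step 9
Reactants: 12 5-(chloromethyl)-1,2,3-tris(benzyloxy)benzene; 13 prop-2-yn-1-ol
Product: 16 2-[3,4,5-tris(benzyloxy)benzyl]prop-2-en-1-ol, via benzylic Grignard reagent 14 (not isolated), via alkenylmagnesium alkoxide 15 (not isolated)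
Conditions: Mg, THF, 0 °C (dilute); then added to 13 pre-treated with iPrMgCl (1 equiv), CuI (10 mol%), THF, 0 °C to rt; aq NH4Cl
Reagents that add atoms: none
Why: Grignard formation at high dilution (against Wurtz coupling) followed by CuI-catalysed anti-carbomagnesiation of the magnesium alkoxide of propargyl alcohol; chelation puts the benzyl group on the internal carbon, and protonation of the alkenylmagnesium gives the 2-substituted allyl alcohol.

Step 10
Reactants: 10 dimer phenol; 16 2-[3,4,5-tris(benzyloxy)benzyl]prop-2-en-1-ol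
Product: 17 dimer aryl 2-[3,4,5-tris(benzyloxy)benzyl]allyl ether
Conditions: PPh3, DIAD, THF, 0 °C to rt
Reagents that add atoms: none
Why: Mitsunobu etherification; the phenol is the only acidic hydroxyl in 10 and is alkylated by the primary allylic alcohol, and SN2 and SN2' attack give the same product because the two allyl termini are equivalent.

Step 11
Reactants: 17 dimer aryl 2-[3,4,5-tris(benzyloxy)benzyl]allyl ether
Product: 18 dimer ortho-allyl phenol [2-hydroxy-4,6-bis(benzyloxy)-3-{2-[tris(benzyloxy)benzyl]allyl}phenyl at middle C4β]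
Conditions: N,N-diethylaniline, 180 °C, argon, sealed tube
Reagents that add atoms: none
Why: aromatic Claisen rearrangement ([3,3] shift, then tautomerisation); only one ortho carbon bears hydrogen, so the allyl unit is delivered there, forming the future C4–C4a bond of the bottom unit and regenerating the phenol; migration toward the substituted ortho carbon is disfavoured by the bulky flavanyl group.

Step 12
Reactants: 18 dimer ortho-allyl phenol
Product: 19 tert-butyldimethylsilyl ether of 18
Conditions: TBSOTf, 2,6-lutidine, CH2Cl2, 0 °C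
Reagents that add atoms: tert-butyldimethylsilyl trifluoromethanesulfonate, CC(C)(C)[Si](C)(C)OS(=O)(=O)C(F)(F)F
Why: silylation of the hindered phenol with the silyl triflate; the ether prevents hemiketal or benzofuran formation and phenol oxidation in step 13 and keeps a nucleophilic phenoxide away from the sulfonyl azide in step 14.

Step 13
Reactants: 19 tert-butyldimethylsilyl ether of 18
Product: 21 silyl-protected 1,3-diarylpropan-2-one, via vicinal diol 20 (not isolated)
Conditions: OsO4 (2 mol%), NaIO4 (4 equiv), 2,6-lutidine, 1,4-dioxane/H2O 3:1, rt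
Reagents that add atoms: sodium periodate, [Na+].[O-]I(=O)(=O)=O
Why: Lemieux–Johnson cleavage: OsO4-catalysed dihydroxylation of the only alkene and periodate cleavage of the diol give the ketone; lutidine buffering spares the benzylic interflavan bonds, and no oxidisable sulfur remains at this stage.

Step 14
Reactants: 21 silyl-protected 1,3-diarylpropan-2-one
Product: 22 silyl-protected α-aryl-α-diazo ketone
Conditions: 4-acetamidobenzenesulfonyl azide (1.1 equiv), DBU (1.5 equiv), MeCN/CH2Cl2, 0 °C to rt
Reagents that add atoms: 4-acetamidobenzenesulfonyl azide, CC(=O)Nc1ccc(cc1)S(=O)(=O)N=[N+]=[N-]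
Why: Regitz diazo transfer to a benzyl ketone; DBU enolises toward the methylene beside the unhindered 3,4,5-tris(benzyloxy)phenyl ring (the other methylene sits on a 2,6-disubstituted ring that cannot conjugate with the enolate and is shielded), and a near-stoichiometric amount of azide limits double transfer.

Step 15
Reactants: 22 silyl-protected α-aryl-α-diazo ketone
Product: 23 α-aryl-α-diazo ketone with free ortho phenol (key-step precursor)
Conditions: TBAF, AcOH, THF, 0 °C
Reagents that add atoms: none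
Why: fluoride cleavage of the aryl silyl ether, buffered with acetic acid so that neither the gallate nor the diazo ketone meets free base; the phenol is released only directly before it is needed.

Step 16
Reactants: 23 α-aryl-α-diazo ketone with free ortho phenol
Product: 24 benzylated trimer with the bottom unit as flavan-3-one
Conditions: Rh2(OAc)4 (2 mol%), CH2Cl2 (0.005 M, slow addition of 23), rt, argon
Reagents that add atoms: none
Why: Rh2(OAc)4 takes N2 out of the donor/acceptor diazo ketone and leaves an electrophilic rhodium carbene at the future C2. The phenol oxygen on C8a adds to this carbon (a 6-exo attack on the Rh=C bond that closes the ring O1–C2–C3–C4–C4a–C8a) to give an oxonium ylide, and a 1,2-proton shift with release of the catalyst completes the O–H insertion. The closest known reaction type is the intramolecular rhodium-carbene O–H insertion of 1-diazo-3-(2-hydroxyaryl)propan-2-ones to chroman-3-ones, together with the intermolecular insertion of α-aryl-α-diazo ketones into phenols. The new C2 centre is not controlled here: it is benzylic, α to oxygen and α to the ketone, so both epimers form and equilibrate, and its configuration is set in step 17. The step needs chemoselectivity for O–H insertion over Wolff rearrangement, carbene dimerisation, insertion into benzylic C–H bonds and addition to the arenes. This is secured by the phenol sitting five atoms from the carbene carbon, by the high intrinsic rate of phenol O–H insertion, by the aryl donor that moderates the carbene, and by slow addition at high dilution. A 1,2-hydride shift cannot interfere because the carbene carbon bears only an aryl and an acyl group. The flavan-3-one is enolisable and air-sensitive and is reduced without storage.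

Step 17
Reactants: 24 benzylated trimer with the bottom unit as flavan-3-one
Product: 25 nonadeca-O-benzyl trimer with free bottom 3-hydroxyl
Conditions: RuCl(p-cymene)(TsDPEN) (5 mol%, the enantiomer that gives the drawn configuration), HCO2H/Et3N (5:2), CH2Cl2, 30 °C, argon
Reagents that add atoms: none
Why: Noyori-type asymmetric transfer hydrogenation under dynamic kinetic resolution; the amine/formate medium keeps the C2 epimers of 24 in equilibrium through the enol, hydride is delivered to C3 anti to the C2 aryl group (hence 2,3-cis), and the chiral ruthenium hydride reduces the 2R epimer faster from the Si face of C3 to give the (2R,3R) bottom unit; no other stereocentre is enolisable.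

Step 18
Reactants: 25 nonadeca-O-benzyl trimer with free bottom 3-hydroxyl
Product: 26 CNP0278699.1 [epigallocatechin-(4β→8)-epigallocatechin 3-O-gallate-(4β→8)-epigallocatechin]
Conditions: H2 (1 atm), Pd(OH)2/C, THF/MeOH/H2O, rt
Reagents that add atoms: none
Why: hydrogenolysis of all nineteen benzyl ethers under neutral conditions; the gallate ester, the interflavan bonds and the pyran C2–O bonds are known to survive these conditions in flavan-3-ol oligomers, and no stereocentre is affected.

## Compound list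

1 | (−)-epigallocatechin, (2R,3R)-2-(3,4,5-trihydroxyphenyl)chromane-3,5,7-triol | Oc1cc(O)c2c(c1)O[C@H](c1cc(O)c(O)c(O)c1)[C@H](O)C2 | starting material

2 | 5,7,3',4',5'-penta-O-benzyl-(−)-epigallocatechin (2R,3R; free 3-OH) | O[C@@H]1Cc2c(OCc9ccccc9)cc(OCc9ccccc9)cc2O[C@@H]1c1cc(OCc9ccccc9)c(OCc9ccccc9)c(OCc9ccccc9)c1 | intermediate

3 | 4β-(2-ethoxyethoxy)-5,7,3',4',5'-penta-O-benzylepigallocatechin (2,3-cis, 3,4-trans; free 3-OH) | O[C@@H]1[C@@H](OCCOCC)c2c(OCc9ccccc9)cc(OCc9ccccc9)cc2O[C@@H]1c1cc(OCc9ccccc9)c(OCc9ccccc9)c(OCc9ccccc9)c1 | intermediate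

4 | 3,5,7,3',4',5'-hexa-O-benzyl-4β-(2-ethoxyethoxy)epigallocatechin (top donor) | O(Cc9ccccc9)[C@@H]1[C@@H](OCCOCC)c2c(OCc9ccccc9)cc(OCc9ccccc9)cc2O[C@@H]1c1cc(OCc9ccccc9)c(OCc9ccccc9)c(OCc9ccccc9)c1 | intermediate

5 | 4β-(2,6-dimethylphenylthio)-5,7,3',4',5'-penta-O-benzylepigallocatechin (free 3-OH) | O[C@@H]1[C@@H](Sc8c(C)cccc8C)c2c(OCc9ccccc9)cc(OCc9ccccc9)cc2O[C@@H]1c1cc(OCc9ccccc9)c(OCc9ccccc9)c(OCc9ccccc9)c1 | intermediate

6 | 3,4,5-tris(benzyloxy)benzoic acid | OC(=O)c1cc(OCc9ccccc9)c(OCc9ccccc9)c(OCc9ccccc9)c1 | starting material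

7 | 4β-(2,6-dimethylphenylthio)-5,7,3',4',5'-penta-O-benzylepigallocatechin 3-O-[3,4,5-tris(benzyloxy)benzoate] (middle acceptor) | O=C(O[C@@H]1[C@@H](Sc8c(C)cccc8C)c2c(OCc9ccccc9)cc(OCc9ccccc9)cc2O[C@@H]1c1cc(OCc9ccccc9)c(OCc9ccccc9)c(OCc9ccccc9)c1)c1cc(OCc9ccccc9)c(OCc9ccccc9)c(OCc9ccccc9)c1 | intermediate

8 | top–middle dimer thioether: hexa-O-benzylepigallocatechin-(4β→8)-[4β-(2,6-dimethylphenylthio)-penta-O-benzylepigallocatechin 3-O-tris(benzyloxy)benzoate] | O=C(O[C@@H]1[C@@H](Sc8c(C)cccc8C)c2c(OCc9ccccc9)cc(OCc9ccccc9)c([C@H]3c4c(OCc9ccccc9)cc(OCc9ccccc9)cc4O[C@H](c4cc(OCc9ccccc9)c(OCc9ccccc9)c(OCc9ccccc9)c4)[C@@H]3OCc9ccccc9)c2O[C@@H]1c1cc(OCc9ccccc9)c(OCc9ccccc9)c(OCc9ccccc9)c1)c1cc(OCc9ccccc9)c(OCc9ccccc9)c(OCc9ccccc9)c1 | intermediate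

9 | 3,5-bis(benzyloxy)phenol | Oc1cc(OCc9ccccc9)cc(OCc9ccccc9)c1 | starting material

10 | dimer phenol: as 8, with 2-hydroxy-4,6-bis(benzyloxy)phenyl at middle C4 (4β) in place of the arylthio group | O=C(O[C@@H]1[C@@H](c2c(OCc9ccccc9)cc(OCc9ccccc9)cc2O)c2c(OCc9ccccc9)cc(OCc9ccccc9)c([C@H]3c4c(OCc9ccccc9)cc(OCc9ccccc9)cc4O[C@H](c4cc(OCc9ccccc9)c(OCc9ccccc9)c(OCc9ccccc9)c4)[C@@H]3OCc9ccccc9)c2O[C@@H]1c1cc(OCc9ccccc9)c(OCc9ccccc9)c(OCc9ccccc9)c1)c1cc(OCc9ccccc9)c(OCc9ccccc9)c(OCc9ccccc9)c1 | intermediate

11 | [3,4,5-tris(benzyloxy)phenyl]methanol | OCc1cc(OCc9ccccc9)c(OCc9ccccc9)c(OCc9ccccc9)c1 | starting material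

12 | 5-(chloromethyl)-1,2,3-tris(benzyloxy)benzene | ClCc1cc(OCc9ccccc9)c(OCc9ccccc9)c(OCc9ccccc9)c1 | intermediate

13 | prop-2-yn-1-ol (propargyl alcohol) | OCC#C | starting material

14 | [3,4,5-tris(benzyloxy)benzyl]magnesium chloride | Cl[Mg]Cc1cc(OCc9ccccc9)c(OCc9ccccc9)c(OCc9ccccc9)c1 | intermediate (not isolated)

15 | chloromagnesium (Z)-3-(chloromagnesio)-2-[3,4,5-tris(benzyloxy)benzyl]prop-2-en-1-olate | Cl[Mg]OC/C(Cc1cc(OCc9ccccc9)c(OCc9ccccc9)c(OCc9ccccc9)c1)=C\[Mg]Cl | intermediate (not isolated)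

16 | 2-[3,4,5-tris(benzyloxy)benzyl]prop-2-en-1-ol | OCC(=C)Cc1cc(OCc9ccccc9)c(OCc9ccccc9)c(OCc9ccccc9)c1 | intermediate

17 | dimer aryl allyl ether: as 10, with the phenol oxygen carrying a 2-[3,4,5-tris(benzyloxy)benzyl]allyl group | O=C(O[C@@H]1[C@@H](c2c(OCc9ccccc9)cc(OCc9ccccc9)cc2OCC(=C)Cc3cc(OCc9ccccc9)c(OCc9ccccc9)c(OCc9ccccc9)c3)c2c(OCc9ccccc9)cc(OCc9ccccc9)c([C@H]3c4c(OCc9ccccc9)cc(OCc9ccccc9)cc4O[C@H](c4cc(OCc9ccccc9)c(OCc9ccccc9)c(OCc9ccccc9)c4)[C@@H]3OCc9ccccc9)c2O[C@@H]1c1cc(OCc9ccccc9)c(OCc9ccccc9)c(OCc9ccccc9)c1)c1cc(OCc9ccccc9)c(OCc9ccccc9)c(OCc9ccccc9)c1 | intermediate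

18 | dimer ortho-allyl phenol: aryl group at middle C4β is 2-hydroxy-4,6-bis(benzyloxy)-3-{2-[3,4,5-tris(benzyloxy)benzyl]prop-2-enyl}phenyl | O=C(O[C@@H]1[C@@H](c2c(OCc9ccccc9)cc(OCc9ccccc9)c(CC(=C)Cc3cc(OCc9ccccc9)c(OCc9ccccc9)c(OCc9ccccc9)c3)c2O)c2c(OCc9ccccc9)cc(OCc9ccccc9)c([C@H]3c4c(OCc9ccccc9)cc(OCc9ccccc9)cc4O[C@H](c4cc(OCc9ccccc9)c(OCc9ccccc9)c(OCc9ccccc9)c4)[C@@H]3OCc9ccccc9)c2O[C@@H]1c1cc(OCc9ccccc9)c(OCc9ccccc9)c(OCc9ccccc9)c1)c1cc(OCc9ccccc9)c(OCc9ccccc9)c(OCc9ccccc9)c1 | intermediate

19 | tert-butyldimethylsilyl ether of 18 | O=C(O[C@@H]1[C@@H](c2c(OCc9ccccc9)cc(OCc9ccccc9)c(CC(=C)Cc3cc(OCc9ccccc9)c(OCc9ccccc9)c(OCc9ccccc9)c3)c2O[Si](C)(C)C(C)(C)C)c2c(OCc9ccccc9)cc(OCc9ccccc9)c([C@H]3c4c(OCc9ccccc9)cc(OCc9ccccc9)cc4O[C@H](c4cc(OCc9ccccc9)c(OCc9ccccc9)c(OCc9ccccc9)c4)[C@@H]3OCc9ccccc9)c2O[C@@H]1c1cc(OCc9ccccc9)c(OCc9ccccc9)c(OCc9ccccc9)c1)c1cc(OCc9ccccc9)c(OCc9ccccc9)c(OCc9ccccc9)c1 | intermediate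

20 | vicinal diol from 19 (side chain CH2–C(OH)(CH2OH)–CH2Ar; mixture at the new carbinol carbon) | O=C(O[C@@H]1[C@@H](c2c(OCc9ccccc9)cc(OCc9ccccc9)c(CC(O)(CO)Cc3cc(OCc9ccccc9)c(OCc9ccccc9)c(OCc9ccccc9)c3)c2O[Si](C)(C)C(C)(C)C)c2c(OCc9ccccc9)cc(OCc9ccccc9)c([C@H]3c4c(OCc9ccccc9)cc(OCc9ccccc9)cc4O[C@H](c4cc(OCc9ccccc9)c(OCc9ccccc9)c(OCc9ccccc9)c4)[C@@H]3OCc9ccccc9)c2O[C@@H]1c1cc(OCc9ccccc9)c(OCc9ccccc9)c(OCc9ccccc9)c1)c1cc(OCc9ccccc9)c(OCc9ccccc9)c(OCc9ccccc9)c1 | intermediate (not isolated)

21 | silyl-protected ketone (side chain CH2–CO–CH2Ar, Ar = 3,4,5-tris(benzyloxy)phenyl) | O=C(O[C@@H]1[C@@H](c2c(OCc9ccccc9)cc(OCc9ccccc9)c(CC(=O)Cc3cc(OCc9ccccc9)c(OCc9ccccc9)c(OCc9ccccc9)c3)c2O[Si](C)(C)C(C)(C)C)c2c(OCc9ccccc9)cc(OCc9ccccc9)c([C@H]3c4c(OCc9ccccc9)cc(OCc9ccccc9)cc4O[C@H](c4cc(OCc9ccccc9)c(OCc9ccccc9)c(OCc9ccccc9)c4)[C@@H]3OCc9ccccc9)c2O[C@@H]1c1cc(OCc9ccccc9)c(OCc9ccccc9)c(OCc9ccccc9)c1)c1cc(OCc9ccccc9)c(OCc9ccccc9)c(OCc9ccccc9)c1 | intermediate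

22 | silyl-protected α-aryl-α-diazo ketone (side chain CH2–CO–C(=N2)Ar) | O=C(O[C@@H]1[C@@H](c2c(OCc9ccccc9)cc(OCc9ccccc9)c(CC(=O)C(=[N+]=[N-])c3cc(OCc9ccccc9)c(OCc9ccccc9)c(OCc9ccccc9)c3)c2O[Si](C)(C)C(C)(C)C)c2c(OCc9ccccc9)cc(OCc9ccccc9)c([C@H]3c4c(OCc9ccccc9)cc(OCc9ccccc9)cc4O[C@H](c4cc(OCc9ccccc9)c(OCc9ccccc9)c(OCc9ccccc9)c4)[C@@H]3OCc9ccccc9)c2O[C@@H]1c1cc(OCc9ccccc9)c(OCc9ccccc9)c(OCc9ccccc9)c1)c1cc(OCc9ccccc9)c(OCc9ccccc9)c(OCc9ccccc9)c1 | intermediate

23 | α-aryl-α-diazo ketone with free ortho phenol on the ring attached to middle C4β (key-step precursor) | O=C(O[C@@H]1[C@@H](c2c(OCc9ccccc9)cc(OCc9ccccc9)c(CC(=O)C(=[N+]=[N-])c3cc(OCc9ccccc9)c(OCc9ccccc9)c(OCc9ccccc9)c3)c2O)c2c(OCc9ccccc9)cc(OCc9ccccc9)c([C@H]3c4c(OCc9ccccc9)cc(OCc9ccccc9)cc4O[C@H](c4cc(OCc9ccccc9)c(OCc9ccccc9)c(OCc9ccccc9)c4)[C@@H]3OCc9ccccc9)c2O[C@@H]1c1cc(OCc9ccccc9)c(OCc9ccccc9)c(OCc9ccccc9)c1)c1cc(OCc9ccccc9)c(OCc9ccccc9)c(OCc9ccccc9)c1 | intermediate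

24 | benzylated trimer with the bottom unit as 5,7,3',4',5'-penta-O-benzylflavan-3-one (C2 epimers interconvert; 2R drawn) | O=C(O[C@@H]1[C@@H](c2c(OCc9ccccc9)cc(OCc9ccccc9)c3c2O[C@H](c2cc(OCc9ccccc9)c(OCc9ccccc9)c(OCc9ccccc9)c2)C(=O)C3)c2c(OCc9ccccc9)cc(OCc9ccccc9)c([C@H]3c4c(OCc9ccccc9)cc(OCc9ccccc9)cc4O[C@H](c4cc(OCc9ccccc9)c(OCc9ccccc9)c(OCc9ccccc9)c4)[C@@H]3OCc9ccccc9)c2O[C@@H]1c1cc(OCc9ccccc9)c(OCc9ccccc9)c(OCc9ccccc9)c1)c1cc(OCc9ccccc9)c(OCc9ccccc9)c(OCc9ccccc9)c1 | intermediate

25 | nonadeca-O-benzyl trimer: all 18 phenols and top O3 benzylated, middle O3 galloylated, bottom unit (2R,3R) with free 3-OH | O=C(O[C@@H]1[C@@H](c2c(OCc9ccccc9)cc(OCc9ccccc9)c3c2O[C@H](c2cc(OCc9ccccc9)c(OCc9ccccc9)c(OCc9ccccc9)c2)[C@H](O)C3)c2c(OCc9ccccc9)cc(OCc9ccccc9)c([C@H]3c4c(OCc9ccccc9)cc(OCc9ccccc9)cc4O[C@H](c4cc(OCc9ccccc9)c(OCc9ccccc9)c(OCc9ccccc9)c4)[C@@H]3OCc9ccccc9)c2O[C@@H]1c1cc(OCc9ccccc9)c(OCc9ccccc9)c(OCc9ccccc9)c1)c1cc(OCc9ccccc9)c(OCc9ccccc9)c(OCc9ccccc9)c1 | intermediate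

26 | CNP0278699.1, epigallocatechin-(4β→8)-epigallocatechin 3-O-gallate-(4β→8)-epigallocatechin | O=C(O[C@@H]1[C@@H](c2c(O)cc(O)c3c2O[C@H](c2cc(O)c(O)c(O)c2)[C@H](O)C3)c2c(O)cc(O)c([C@H]3c4c(O)cc(O)cc4O[C@H](c4cc(O)c(O)c(O)c4)[C@@H]3O)c2O[C@@H]1c1cc(O)c(O)c(O)c1)c1cc(O)c(O)c(O)c1 | target

## Step count and least certain steps

Total step count: 18. Longest linear sequence: 15 steps (steps 1, 2, 4, 5, 6, 7 and 10 to 18).

**Step 16 (key step).** The phenol is flanked on both sides, so oxygen attack on the rhodium carbene may be slow enough for carbene dimerisation, Wolff rearrangement or insertion into benzylic C–H bonds of neighbouring benzyl ethers to compete; the enolisable product may also degrade by air oxidation. The fallback avoids carbene chemistry and sets out from ketone 21. Regioselective enolisation on the gallyl side (KN(SiMe3)2, THF, −78 °C) and hydroxylation with 2-(phenylsulfonyl)-3-phenyloxaziridine would give the silyl-protected α-hydroxy ketone F1. Buffered fluoride would release the phenolic α-hydroxy ketone F2. An intramolecular Mitsunobu etherification (PPh3, DIAD) would then close O1–C2 by displacement at the benzylic, α-keto carbinol carbon and come back to the route at 24.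

**Step 17.** Both carbons flanking the ketone are benzylic in type, so the catalyst may distinguish the two C2 epimers poorly, or the remote chirality of the dimer may be mismatched with it; reduction may also be slower than loss of the ketone through its enol. The fallback replaces reagent control by separation and recycling and sets out from 24. LiBH(s-Bu)3 in THF at −78 °C reduces each C2 epimer anti to its aryl group, giving 25 together with its bottom-unit (2S,3S) diastereomer F3. The two are separated by chromatography, and F3 is oxidised with Dess–Martin periodinane back to 24 and resubmitted; the sequence comes back to the route at 25.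

**Step 6.** The thioether of 7 may ionise prematurely, or its sulfur may be alkylated by the donor cation with transfer of the arylthio group; either leads to scrambling and oligomers, and some attack through C6 is also possible. The fallback removes sulfur from the plan and sets out from 2, 6 and 4. Steglich esterification of 2 with 6 gives octa-O-benzyl epigallocatechin gallate F4. TMSOTf-mediated coupling of 4 with excess F4 gives the dimer F5 without a C4 substituent on the middle unit. Oxidation of F5 with DDQ in the presence of 2-ethoxyethanol introduces the leaving group at middle C4 and gives the 4β-(2-ethoxyethoxy) dimer F6. TMSOTf with excess 9 then ionises F6 and returns to the route at 10.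

**Step 7.** Attack may occur through the para carbon of 9 or through its oxygen, the aryl thioether may ionise sluggishly with AgBF4 alone, and the acid released may cleave the top–middle bond. The fallback blocks the para position and sets out from 9. Bromination with N-bromosuccinimide para to the hydroxyl gives 4-bromo-3,5-bis(benzyloxy)phenol F7 (separated from any ortho isomer). AgBF4-mediated coupling with 8 gives the bromo phenol adduct F8, and radical hydrodebromination (Bu3SnH, AIBN, toluene, 90 °C) returns to the route at 10. If ionisation itself is the obstacle, the oxygen leaving group of the step 6 fallback serves.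

**Step 11.** At 180 °C the allyl group may migrate by way of the blocked ortho carbon to the para position, the product phenol may cyclise onto its 1,1-disubstituted alkene, or the large substrate may decompose. The fallback moves the rearrangement to a small molecule and sets out from 9 and 16. Mitsunobu etherification gives the monomeric aryl allyl ether F9, and Claisen rearrangement gives 2-{2-[3,4,5-tris(benzyloxy)benzyl]allyl}-3,5-bis(benzyloxy)phenol F10. F10 is then coupled with 8 (AgBF4, 2,6-di-tert-butyl-4-methylpyridine as acid scavenger, THF, 0 °C) through its remaining carbon ortho to OH, the position that corresponds to C8 of a flavan, and the sequence comes back to the route at 18.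

## Further compounds

F1 | step 16 | silyl-protected α-hydroxy ketone (side chain CH2–CO–CH(OH)Ar; either carbinol epimer) | O=C(O[C@@H]1[C@@H](c2c(OCc9ccccc9)cc(OCc9ccccc9)c(CC(=O)C(O)c3cc(OCc9ccccc9)c(OCc9ccccc9)c(OCc9ccccc9)c3)c2O[Si](C)(C)C(C)(C)C)c2c(OCc9ccccc9)cc(OCc9ccccc9)c([C@H]3c4c(OCc9ccccc9)cc(OCc9ccccc9)cc4O[C@H](c4cc(OCc9ccccc9)c(OCc9ccccc9)c(OCc9ccccc9)c4)[C@@H]3OCc9ccccc9)c2O[C@@H]1c1cc(OCc9ccccc9)c(OCc9ccccc9)c(OCc9ccccc9)c1)c1cc(OCc9ccccc9)c(OCc9ccccc9)c(OCc9ccccc9)c1

F2 | step 16 | phenolic α-hydroxy ketone (F1 without the silyl group) | O=C(O[C@@H]1[C@@H](c2c(OCc9ccccc9)cc(OCc9ccccc9)c(CC(=O)C(O)c3cc(OCc9ccccc9)c(OCc9ccccc9)c(OCc9ccccc9)c3)c2O)c2c(OCc9ccccc9)cc(OCc9ccccc9)c([C@H]3c4c(OCc9ccccc9)cc(OCc9ccccc9)cc4O[C@H](c4cc(OCc9ccccc9)c(OCc9ccccc9)c(OCc9ccccc9)c4)[C@@H]3OCc9ccccc9)c2O[C@@H]1c1cc(OCc9ccccc9)c(OCc9ccccc9)c(OCc9ccccc9)c1)c1cc(OCc9ccccc9)c(OCc9ccccc9)c(OCc9ccccc9)c1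

F3 | step 17 | diastereomer of 25 with a (2S,3S) bottom unit | O=C(O[C@@H]1[C@@H](c2c(OCc9ccccc9)cc(OCc9ccccc9)c3c2O[C@@H](c2cc(OCc9ccccc9)c(OCc9ccccc9)c(OCc9ccccc9)c2)[C@@H](O)C3)c2c(OCc9ccccc9)cc(OCc9ccccc9)c([C@H]3c4c(OCc9ccccc9)cc(OCc9ccccc9)cc4O[C@H](c4cc(OCc9ccccc9)c(OCc9ccccc9)c(OCc9ccccc9)c4)[C@@H]3OCc9ccccc9)c2O[C@@H]1c1cc(OCc9ccccc9)c(OCc9ccccc9)c(OCc9ccccc9)c1)c1cc(OCc9ccccc9)c(OCc9ccccc9)c(OCc9ccccc9)c1

F4 | step 6 | octa-O-benzyl-(−)-epigallocatechin gallate | O=C(O[C@@H]1Cc2c(OCc9ccccc9)cc(OCc9ccccc9)cc2O[C@@H]1c1cc(OCc9ccccc9)c(OCc9ccccc9)c(OCc9ccccc9)c1)c1cc(OCc9ccccc9)c(OCc9ccccc9)c(OCc9ccccc9)c1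

F5 | step 6 | top–middle dimer without a middle C4 substituent | O=C(O[C@@H]1Cc2c(OCc9ccccc9)cc(OCc9ccccc9)c([C@H]3c4c(OCc9ccccc9)cc(OCc9ccccc9)cc4O[C@H](c4cc(OCc9ccccc9)c(OCc9ccccc9)c(OCc9ccccc9)c4)[C@@H]3OCc9ccccc9)c2O[C@@H]1c1cc(OCc9ccccc9)c(OCc9ccccc9)c(OCc9ccccc9)c1)c1cc(OCc9ccccc9)c(OCc9ccccc9)c(OCc9ccccc9)c1

F6 | step 6 | top–middle dimer with 4β-(2-ethoxyethoxy) at middle C4 | O=C(O[C@@H]1[C@@H](OCCOCC)c2c(OCc9ccccc9)cc(OCc9ccccc9)c([C@H]3c4c(OCc9ccccc9)cc(OCc9ccccc9)cc4O[C@H](c4cc(OCc9ccccc9)c(OCc9ccccc9)c(OCc9ccccc9)c4)[C@@H]3OCc9ccccc9)c2O[C@@H]1c1cc(OCc9ccccc9)c(OCc9ccccc9)c(OCc9ccccc9)c1)c1cc(OCc9ccccc9)c(OCc9ccccc9)c(OCc9ccccc9)c1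

F7 | step 7 | 4-bromo-3,5-bis(benzyloxy)phenol | Oc1cc(OCc9ccccc9)c(Br)c(OCc9ccccc9)c1

F8 | step 7 | bromo analogue of 10 (3-bromo-6-hydroxy-2,4-bis(benzyloxy)phenyl at middle C4β) | O=C(O[C@@H]1[C@@H](c2c(OCc9ccccc9)c(Br)c(OCc9ccccc9)cc2O)c2c(OCc9ccccc9)cc(OCc9ccccc9)c([C@H]3c4c(OCc9ccccc9)cc(OCc9ccccc9)cc4O[C@H](c4cc(OCc9ccccc9)c(OCc9ccccc9)c(OCc9ccccc9)c4)[C@@H]3OCc9ccccc9)c2O[C@@H]1c1cc(OCc9ccccc9)c(OCc9ccccc9)c(OCc9ccccc9)c1)c1cc(OCc9ccccc9)c(OCc9ccccc9)c(OCc9ccccc9)c1

F9 | step 11 | 1,3-bis(benzyloxy)-5-{2-[3,4,5-tris(benzyloxy)benzyl]allyloxy}benzene | C=C(COc1cc(OCc9ccccc9)cc(OCc9ccccc9)c1)Cc1cc(OCc9ccccc9)c(OCc9ccccc9)c(OCc9ccccc9)c1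

F10 | step 11 | 2-{2-[3,4,5-tris(benzyloxy)benzyl]allyl}-3,5-bis(benzyloxy)phenol | Oc1cc(OCc9ccccc9)cc(OCc9ccccc9)c1CC(=C)Cc1cc(OCc9ccccc9)c(OCc9ccccc9)c(OCc9ccccc9)c1

A1 | alternative 1 | top unit carrying 2-hydroxy-4-benzyloxy-6-(triisopropylsiloxy)phenyl at C4β | Oc1cc(OCc9ccccc9)cc(O[Si](C(C)C)(C(C)C)C(C)C)c1[C@H]3c4c(OCc9ccccc9)cc(OCc9ccccc9)cc4O[C@H](c4cc(OCc9ccccc9)c(OCc9ccccc9)c(OCc9ccccc9)c4)[C@@H]3OCc9ccccc9

A2 | alternative 1 | top-unit siloxyalkyne: hexa-O-benzylepigallocatechin with a (triisopropylsiloxy)ethynyl group at C4β | CC(C)[Si](C(C)C)(C(C)C)OC#C[C@H]3c4c(OCc9ccccc9)cc(OCc9ccccc9)cc4O[C@H](c4cc(OCc9ccccc9)c(OCc9ccccc9)c(OCc9ccccc9)c4)[C@@H]3OCc9ccccc9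

A3 | alternative 1 | 3-benzyloxycyclobut-2-en-1-one | O=C1CC(OCc9ccccc9)=C1

A4 | alternative 2 | benzylated trimer with a tert-butyldimethylsilyl ether at middle O3 | CC(C)(C)[Si](C)(C)O[C@@H]1[C@@H](c2c(OCc9ccccc9)cc(OCc9ccccc9)c3c2O[C@H](c2cc(OCc9ccccc9)c(OCc9ccccc9)c(OCc9ccccc9)c2)[C@H](OCc9ccccc9)C3)c2c(OCc9ccccc9)cc(OCc9ccccc9)c([C@H]3c4c(OCc9ccccc9)cc(OCc9ccccc9)cc4O[C@H](c4cc(OCc9ccccc9)c(OCc9ccccc9)c(OCc9ccccc9)c4)[C@@H]3OCc9ccccc9)c2O[C@@H]1c1cc(OCc9ccccc9)c(OCc9ccccc9)c(OCc9ccccc9)c1

A5 | alternative 2 | open-chain precursor of A4: middle C8 bears CH(OH)–CH(OBn)–CH(Ar)–O–[3,5-bis(benzyloxy)phenyl] (either carbinol epimer) | CC(C)(C)[Si](C)(C)O[C@@H]1[C@@H](c2c(OCc9ccccc9)cc(OCc9ccccc9)c3c2O[C@H](c2cc(OCc9ccccc9)c(OCc9ccccc9)c(OCc9ccccc9)c2)[C@H](OCc9ccccc9)C3)c2c(OCc9ccccc9)cc(OCc9ccccc9)c(C(O)[C@@H](OCc9ccccc9)[C@@H](c4cc(OCc9ccccc9)c(OCc9ccccc9)c(OCc9ccccc9)c4)Oc4cc(OCc9ccccc9)cc(OCc9ccccc9)c4)c2O[C@@H]1c1cc(OCc9ccccc9)c(OCc9ccccc9)c(OCc9ccccc9)c1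

A6 | alternative 3 | benzylated trimer with a pinacolboryl group at middle C3 | CC1(C)OB(OC1(C)C)[C@@H]5[C@@H](c2c(OCc9ccccc9)cc(OCc9ccccc9)c3c2O[C@H](c2cc(OCc9ccccc9)c(OCc9ccccc9)c(OCc9ccccc9)c2)[C@H](OCc9ccccc9)C3)c2c(OCc9ccccc9)cc(OCc9ccccc9)c([C@H]3c4c(OCc9ccccc9)cc(OCc9ccccc9)cc4O[C@H](c4cc(OCc9ccccc9)c(OCc9ccccc9)c(OCc9ccccc9)c4)[C@@H]3OCc9ccccc9)c2O[C@@H]5c1cc(OCc9ccccc9)c(OCc9ccccc9)c(OCc9ccccc9)c1

A7 | alternative 3 | top-unit phenol: hexa-O-benzylepigallocatechin with 2-hydroxy-4,6-bis(benzyloxy)phenyl at C4β | Oc1cc(OCc9ccccc9)cc(OCc9ccccc9)c1[C@H]3c4c(OCc9ccccc9)cc(OCc9ccccc9)cc4O[C@H](c4cc(OCc9ccccc9)c(OCc9ccccc9)c(OCc9ccccc9)c4)[C@@H]3OCc9ccccc9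

A8 | alternative 3 | 3,5,7,3',4',5'-hexa-O-benzylepigallocatechin-8-carbaldehyde | O=Cc1c(OCc9ccccc9)cc(OCc9ccccc9)c2c1O[C@H](c1cc(OCc9ccccc9)c(OCc9ccccc9)c(OCc9ccccc9)c1)[C@H](OCc9ccccc9)C2

A9 | alternative 3 | (Z)-2-[3,4,5-tris(benzyloxy)styryl]-4,4,5,5-tetramethyl-1,3,2-dioxaborolane | CC1(C)OB(OC1(C)C)/C=C\c1cc(OCc9ccccc9)c(OCc9ccccc9)c(OCc9ccccc9)c1

A10 | alternative 3 | o-quinone methide from A7 and A8 (6-methylenecyclohexa-2,4-dienone carrying the bottom flavan-8-yl group on the exocyclic carbon; alkene geometry not specified) | O=C1C(=Cc2c(OCc9ccccc9)cc(OCc9ccccc9)c5c2O[C@H](c2cc(OCc9ccccc9)c(OCc9ccccc9)c(OCc9ccccc9)c2)[C@H](OCc9ccccc9)C5)C(OCc9ccccc9)=CC(OCc9ccccc9)=C1[C@H]3c4c(OCc9ccccc9)cc(OCc9ccccc9)cc4O[C@H](c4cc(OCc9ccccc9)c(OCc9ccccc9)c(OCc9ccccc9)c4)[C@@H]3OCc9ccccc9
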